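**Plan**

- Numbering (isochromene): C1 is the OCH= carbon, O2, C3 carries the acrylic acid, C4, C4a, C5 (enone CH), C6 (ketone), C7 (carbinol), C8 (ester-bearing CH), C8a; ring A is the carbocycle, ring B the pyran; side-chain carbons are primed.
- Feature used: the C7 hydroxyl and the C8 ester carbonyl are cis on neighbouring ring A carbons, so the target is the alcoholysis product of a β-lactone cis-fused across C7–C8.
- Retrosynthetic cuts, in order: the allyl–O bond of a protected acrylic acid; the C8 acyl–O(side chain) bond; O7–C(acyl) and C7–C8 together (β-lactone and ring A); the exocyclic C4a=C5 bond; the C3–vinyl and C8a–C8 bonds on the kojic acid ring; the side-chain C2'–C3' bond.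
- Forward: the pyranone of kojic acid becomes ring B and receives the acetate arm (Negishi), the allyl acrylate (oxidation–Wittig) and the diketone arm (pyrylium condensation, acid unmasking). Ring A and the lactone then close in one operation, the side-chain alkoxide opens the lactone, and the allyl ester is removed last.
- Stereochemistry: the C7/C8 relative configuration comes from the cis ring fusion of the lactone and the absolute configuration from the isothiourea catalyst; C4' comes from (S)-1-bromo-2-methylbutane and C2' from an oxazaborolidine-catalysed ketone reduction.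

Key step: step 7

Assumption: the (R) antipode of HBTM [(R)-2-phenyl-3,4-dihydro-2H-pyrimido[2,1-b][1,3]benzothiazole] is taken to deliver the (7R,8R) lactone by the usual shielding model for isothiourea-bound Z-enolates; the (S) antipode would be used instead, with no other change, if the sense proved opposite.

**Route**

Step 1
Reactants: 1 kojic acid [5-hydroxy-2-(hydroxymethyl)-4H-pyran-4-one]
Product: 2 6-(hydroxymethyl)-4-oxo-4H-pyran-3-yl trifluoromethanesulfonate (kojic acid 5-triflate)
Conditions: PhNTf2 (1.05 equiv), Et3N (1.2 equiv), DMF, 0 °C to rt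
Reagents that add atoms: N-phenylbis(trifluoromethanesulfonimide), O=S(=O)(N(c1ccccc1)S(=O)(=O)C(F)(F)F)C(F)(F)F
Why: The enolic 5-hydroxyl is far more acidic than the primary alcohol, so its ammonium enolate alone should be sulfonylated by the mild triflyl donor in a chemoselective enol triflation.

Step 2
Reactants: 2 kojic acid 5-triflate; 3 tert-butyl bromoacetate
Product: 5 tert-butyl 2-[6-(hydroxymethyl)-4-oxo-4H-pyran-3-yl]acetate, via Reformatsky reagent 4 (not isolated)
Conditions: 3 (3.3 equiv), Zn (Me3SiCl-activated), THF, 40 °C; then 2, Pd2(dba)3 (2.5 mol%), XPhos (10 mol%), THF, 50 °C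
Reagents that add atoms: none
Why: In this Negishi coupling zerovalent palladium inserts into the electron-poor enol triflate and the C-bound zinc ester enolate transmetallates and reductively eliminates to form the C8a–C8 bond, a reagent class that tolerates the pyranone carbonyl and, used in excess, the free hydroxyl.

Step 3
Reactants: 5 tert-butyl 2-[6-(hydroxymethyl)-4-oxo-4H-pyran-3-yl]acetate
Product: 7 allyl (E)-3-[5-(2-tert-butoxy-2-oxoethyl)-4-oxo-4H-pyran-2-yl]prop-2-enoate, via pyranone aldehyde 6 (not isolated)
Conditions: MnO2 (10 equiv), Ph3P=CHCO2CH2CH=CH2 (1.3 equiv), CH2Cl2, reflux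
Reagents that add atoms: allyl (triphenylphosphoranylidene)acetate, C=CCOC(=O)C=P(c1ccccc1)(c1ccccc1)c1ccccc1
Why: The hydroxymethyl group is allylic to the pyranone C=C and should therefore be oxidised by MnO2, and the electrophilic aldehyde is trapped as it forms by the stabilised ylide in a tandem oxidation–Wittig reaction that gives the E-alkene.

Step 4
Reactants: 8 methyl 2,2-dimethoxypropanoate; 9 tert-butyl acetate
Product: 11 tert-butyl 4,4-dimethoxy-3-oxopentanoate, via lithium enolate 10 (not isolated)
Conditions: 9 (2.2 equiv), LiN(SiMe3)2 (2.2 equiv), THF, −78 °C; then 8, −78 to 0 °C; aqueous NH4Cl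
Reagents that add atoms: none
Why: In this crossed Claisen condensation ester 8 has no α-hydrogen and can only be the acceptor, and the second equivalent of enolate 10 stores the β-keto ester as its enolate so that it is not attacked again.

Step 5
Reactants: 7 allyl (E)-3-[5-(2-tert-butoxy-2-oxoethyl)-4-oxo-4H-pyran-2-yl]prop-2-enoate; 11 tert-butyl 4,4-dimethoxy-3-oxopentanoate
Product: 13 tert-butyl 2-{2-[(E)-3-(allyloxy)-3-oxoprop-1-enyl]-5-(2-tert-butoxy-2-oxoethyl)-4H-pyran-4-ylidene}-4,4-dimethoxy-3-oxopentanoate (geometry of the push-pull exocyclic alkene not fixed), via 4-methoxypyrylium triflate 12 (not isolated)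
Conditions: MeOTf (1.1 equiv), CH2Cl2, 0 °C to rt; then 11 (1.2 equiv), iPr2NEt (2.2 equiv), MeCN, 0 °C to rt
Reagents that add atoms: none
Why: O-Methylation turns the pyranone into a 4-methoxypyrylium ion whose C4 undergoes addition–elimination with the stabilised β-keto ester carbanion (the classical pyrylium condensation with active methylene compounds), and because this nucleophile adds reversibly at the ring α-positions while methanol loss from the C4 adduct is irreversible, the C4a=C5 ylidene should result.

Step 6
Reactants: 13 pyranylidene keto diester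
Product: 15 2-{(4Z)-6-[(E)-3-(allyloxy)-3-oxoprop-1-enyl]-4-(2,3-dioxobutylidene)-4H-pyran-3-yl}acetic acid (pyranylidene diketo acid; the Z and E forms of the exocyclic alkene should interconvert), via ylidene diacid 14 (not isolated)
Conditions: CF3CO2H/CH2Cl2/H2O (10:10:1), 0 °C to rt, then 40 °C; toluene azeotrope
Reagents that add atoms: water, O
Why: Acidolysis cleaves both tert-butyl esters and, with water, the dimethyl ketal, and the ylidene β-keto acid 14, once C-protonated to a pyrylium-substituted β-keto acid, should decarboxylate on gentle warming, whereas the allyl ester and the acetic acid arm have no such pathway.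

Step 7
Reactants: 15 pyranylidene diketo acid
Product: 17 tricyclic cis-fused β-lactone (7R,8R): allyl (E)-3-(7-methyl-6-oxo-7,8-dihydro-6H-isochromen-3-yl)prop-2-enoate bearing an oxetan-2-one fused across C7–C8 with the ring oxygen on C7 and the carbonyl carbon on C8, via mixed tosyl anhydride 16 (not isolated)
Conditions: TsCl (1.25 equiv), iPr2NEt (4 equiv), LiCl (1 equiv), (R)-HBTM (20 mol%), CH2Cl2, 0 °C to rt, slow addition of 15
Reagents that add atoms: none
Why: TsCl and iPr2NEt convert the acid into mixed anhydride 16, which acylates the isothiourea; deprotonation at C8 (acidified by the acylammonium group and the C8a=C1 vinyl group) gives a catalyst-bound ammonium enolate that adds to the LiCl-activated C7 ketone, and the C7 alkoxide then attacks the acylammonium carbon and releases the catalyst. The closest known reaction type is the nucleophile-catalysed aldol-lactonization of keto acids to bicyclic β-lactones with tertiary carbinol carbons. Ring A closes by a 6-(enolexo)-exo-trig aldol addition and the β-lactone by a 4-exo-trig acyl substitution, which also makes the aldol irreversible. C8 is set by the enolate face left open by the phenyl group of the catalyst (the Z-enolate is held coplanar by the S···O contact), and C7 follows because the four-membered ring can close only cis-fused on ring A, so the lactone fixes the relative and the catalyst the absolute configuration. The step needs site selectivity for C7 over C6 and a catalysed pathway faster than the racemic background: C6 is a doubly vinylogous ester of O2 and could only close a strained five-membered ring, the push-pull C4a=C5 bond rotates freely so that both alkene isomers of 15 drain through the reactive Z form, and slow addition of 15 keeps free mixed anhydride scarce. C7 sits next to the C6 carbonyl, which disfavours ionisation of the C7–O bond and so protects the lactone against decarboxylation.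

Step 8
Reactants: 18 (S)-1-bromo-2-methylbutane
Product: 20 (S)-4-methylhexan-2-one, via Grignard reagent 19 (not isolated)
Conditions: Mg, Et2O, reflux; then MeC(O)N(OMe)Me, 0 °C; aqueous NH4Cl
Reagents that add atoms: N-methoxy-N-methylacetamide, CC(=O)N(C)OC
Why: Magnesium insertion at the primary carbon leaves the neighbouring stereocentre untouched, and the chelated tetrahedral adduct of the Weinreb ketone synthesis stops the addition at the ketone.

Step 9
Reactants: 20 (S)-4-methylhexan-2-one
Product: 21 (2S,4S)-4-methylhexan-2-ol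
Conditions: (R)-Me-CBS oxazaborolidine [(R)-1-methyl-3,3-diphenyltetrahydro-1H,3H-pyrrolo[1,2-c][1,3,2]oxazaborole] (10 mol%), BH3·SMe2 (0.7 equiv), THF, −20 °C; MeOH quench
Reagents that add atoms: none
Why: In this Corey–Bakshi–Shibata reduction the (R)-oxazaborolidine binds the ketone with the larger 2-methylbutyl group turned away from the catalyst and delivers hydride to the face that gives the (2S) carbinol, the remote C4' centre being unaffected; any (2R) epimer would be removed as the diastereomeric ester after step 10.

Step 10
Reactants: 17 tricyclic cis-fused β-lactone; 21 (2S,4S)-4-methylhexan-2-ol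
Product: 23 (2S,4S)-4-methylhexan-2-yl (7R,8R)-3-[(E)-3-(allyloxy)-3-oxoprop-1-enyl]-7-hydroxy-7-methyl-6-oxo-7,8-dihydro-6H-isochromene-8-carboxylate, via magnesium alkoxide 22 (not isolated)
Conditions: 21 (1.5 equiv), iPrMgCl (1.4 equiv), THF, 0 °C; then 17, THF, −40 to −10 °C; aqueous NH4Cl
Reagents that add atoms: none
Why: The hard magnesium alkoxide should attack the strained lactone at the acyl carbon (strain-release alcoholysis with acyl–oxygen cleavage), which transfers the C8 carboxyl group to the secondary alcohol without touching C7, C8 or C2', and the chelated magnesium aldolate should resist retro-aldol cleavage at low temperature.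

Step 11
Reactants: 23 allyl ester of the target
Product: 24 (E)-3-[(7R,8R)-7-hydroxy-7-methyl-8-{[(2S,4S)-4-methylhexan-2-yl]oxycarbonyl}-6-oxo-7,8-dihydro-6H-isochromen-3-yl]prop-2-enoic acid (CNP0114760.1)
Conditions: Pd(PPh3)4 (5 mol%), PhNHMe (3 equiv), THF, rt
Reagents that add atoms: none
Why: Zerovalent palladium ionises the allyl ester to a π-allyl complex (Tsuji–Trost deallylation) that the weakly basic N-methylaniline captures, which frees the acrylic acid under near-neutral conditions that should leave the β-hydroxy ester, the α-ketol and the pyran untouched.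

**Compound list**

1 | kojic acid | O=C1C=C(CO)OC=C1O | starting material
2 | 6-(hydroxymethyl)-4-oxo-4H-pyran-3-yl trifluoromethanesulfonate | O=C1C=C(CO)OC=C1OS(=O)(=O)C(F)(F)F | intermediate
3 | tert-butyl bromoacetate | CC(C)(C)OC(=O)CBr | starting material
4 | (2-tert-butoxy-2-oxoethyl)zinc bromide (Reformatsky reagent) | CC(C)(C)OC(=O)C[Zn]Br | intermediate
5 | tert-butyl 2-[6-(hydroxymethyl)-4-oxo-4H-pyran-3-yl]acetate | CC(C)(C)OC(=O)CC1=COC(CO)=CC1=O | intermediate
6 | tert-butyl 2-(6-formyl-4-oxo-4H-pyran-3-yl)acetate | CC(C)(C)OC(=O)CC1=COC(C=O)=CC1=O | intermediate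
7 | allyl (E)-3-[5-(2-tert-butoxy-2-oxoethyl)-4-oxo-4H-pyran-2-yl]prop-2-enoate | C=CCOC(=O)/C=C/C1=CC(=O)C(CC(=O)OC(C)(C)C)=CO1 | intermediate
8 | methyl 2,2-dimethoxypropanoate | COC(=O)C(C)(OC)OC | starting material
9 | tert-butyl acetate | CC(=O)OC(C)(C)C | starting material
10 | lithium enolate of tert-butyl acetate | [Li]OC(=C)OC(C)(C)C | intermediate
11 | tert-butyl 4,4-dimethoxy-3-oxopentanoate | CC(OC)(OC)C(=O)CC(=O)OC(C)(C)C | intermediate
12 | 2-[(E)-3-(allyloxy)-3-oxoprop-1-enyl]-5-(2-tert-butoxy-2-oxoethyl)-4-methoxypyrylium trifluoromethanesulfonate | COc1cc(/C=C/C(=O)OCC=C)[o+]cc1CC(=O)OC(C)(C)C.[O-]S(=O)(=O)C(F)(F)F | intermediate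
13 | tert-butyl 2-{2-[(E)-3-(allyloxy)-3-oxoprop-1-enyl]-5-(2-tert-butoxy-2-oxoethyl)-4H-pyran-4-ylidene}-4,4-dimethoxy-3-oxopentanoate | C=CCOC(=O)/C=C/C1=CC(=C(C(=O)OC(C)(C)C)C(=O)C(C)(OC)OC)C(CC(=O)OC(C)(C)C)=CO1 | intermediate
14 | 2-{2-[(E)-3-(allyloxy)-3-oxoprop-1-enyl]-5-(carboxymethyl)-4H-pyran-4-ylidene}-3,4-dioxopentanoic acid | OC(=O)CC1=COC(/C=C/C(=O)OCC=C)=CC1=C(C(=O)O)C(=O)C(C)=O | intermediate
15 | 2-{(4Z)-6-[(E)-3-(allyloxy)-3-oxoprop-1-enyl]-4-(2,3-dioxobutylidene)-4H-pyran-3-yl}acetic acid | OC(=O)CC1=COC(/C=C/C(=O)OCC=C)=C\C1=C\C(=O)C(C)=O | intermediate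
16 | mixed anhydride of 15 with p-toluenesulfonic acid | Cc1ccc(cc1)S(=O)(=O)OC(=O)CC1=COC(/C=C/C(=O)OCC=C)=C\C1=C\C(=O)C(C)=O | intermediate
17 | (7R,8R) tricyclic cis-fused β-lactone (oxetan-2-one across C7–C8, O on C7, C=O on C8; allyl acrylate at C3) | O=C1O[C@@]2(C)C(=O)C=C3C=C(/C=C/C(=O)OCC=C)OC=C3[C@@H]12 | intermediate
18 | (S)-1-bromo-2-methylbutane | CC[C@H](C)CBr | starting material
19 | (S)-2-methylbutylmagnesium bromide | CC[C@H](C)C[Mg]Br | intermediate
20 | (S)-4-methylhexan-2-one | CC[C@H](C)CC(C)=O | intermediate
21 | (2S,4S)-4-methylhexan-2-ol | CC[C@H](C)C[C@H](C)O | intermediate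
22 | chloromagnesium (2S,4S)-4-methylhexan-2-olate | CC[C@H](C)C[C@H](C)O[Mg]Cl | intermediate
23 | (2S,4S)-4-methylhexan-2-yl (7R,8R)-3-[(E)-3-(allyloxy)-3-oxoprop-1-enyl]-7-hydroxy-7-methyl-6-oxo-7,8-dihydro-6H-isochromene-8-carboxylate | CC[C@H](C)C[C@H](C)OC(=O)[C@@H]1C2=COC(/C=C/C(=O)OCC=C)=CC2=CC(=O)[C@]1(C)O | intermediate
24 | (E)-3-[(7R,8R)-7-hydroxy-7-methyl-8-{[(2S,4S)-4-methylhexan-2-yl]oxycarbonyl}-6-oxo-7,8-dihydro-6H-isochromen-3-yl]prop-2-enoic acid | CC[C@H](C)C[C@H](C)OC(=O)[C@@H]1C2=COC(/C=C/C(=O)O)=CC2=CC(=O)[C@]1(C)O | target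

**Step count**

Total: 11 steps. Longest linear sequence: 8 steps (1 to 24 through steps 1, 2, 3, 5, 6, 7, 10 and 11). Steps 4, 8 and 9 make the two side fragments.

**Steps most likely to fail**

Step 7. The base-mediated, catalyst-free aldol of the mixed anhydride (through its ketene or free enolate) may outrun the isothiourea-bound pathway, so that the face of attack at C8 and C7 is poorly controlled. The fallback gives up catalyst control and resolves through the enantiopure side chain. It sets out from 15, which is cyclised under the same activation with the achiral Lewis base 4-pyrrolidinopyridine. This should give the racemic cis-lactone, that is 17 together with its mirror image, the (7S,8S)-lactone F1. The racemate is opened with alkoxide 22 as in step 10 to give 23 and the (7S,8S)-configured diastereomeric ester F2, which are separated by chromatography. The route is rejoined at 23.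

Step 5. The carbanion of 11 may attack the unsubstituted α-carbon of the pyrylium ring (the later C1) and open the ring, or add too slowly at the hindered C4. The fallback forms the C4a=C5 bond by sulfide contraction, in which the carbon–carbon bond can only arise at C4. It sets out from 7, which is thionated with Lawesson's reagent (toluene, 80 °C) to the pyran-4-thione F3. F3 is S-alkylated with 1-bromo-3,3-dimethoxybutan-2-one F4 (from 3,3-dimethoxybutan-2-one and PhNMe3Br3) to the 4-(alkylsulfanyl)pyrylium bromide F5. Et3N and PPh3 then bring about Eschenmoser sulfide contraction (thiirane formation and sulfur extrusion) to the pyranylidene ketal ketone F6. Treatment of F6 with CF3CO2H/CH2Cl2/H2O as in step 6, now with no decarboxylation needed, rejoins the route at 15.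

Step 10. Under the basic alkoxide the magnesium aldolate may undergo retro-aldol ring opening or epimerisation at C8, or the allyl ester may transesterify. The fallback joins the side chain by alkylation of the carboxylate instead of acyl transfer. It sets out from 17, which is hydrolysed with LiOH (1 equiv, THF/H2O, 0 °C) to the (7R,8R)-hydroxy acid F7, whose carboxylate is much less prone to retro-aldol cleavage than the ester. F7 is then esterified under Mitsunobu conditions (PPh3, DIAD, THF, 0 °C) with (2R,4S)-4-methylhexan-2-ol F8, made from 20 with the (S)-oxazaborolidine. Inversion at the carbinol carbon gives the (2S) ester and rejoins the route at 23.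

**Further compounds**

F1 | step 7 | (7S,8S)-enantiomer of lactone 17 | O=C1O[C@]2(C)C(=O)C=C3C=C(/C=C/C(=O)OCC=C)OC=C3[C@H]12
F2 | step 7 | (2S,4S)-4-methylhexan-2-yl (7S,8S)-3-[(E)-3-(allyloxy)-3-oxoprop-1-enyl]-7-hydroxy-7-methyl-6-oxo-7,8-dihydro-6H-isochromene-8-carboxylate | CC[C@H](C)C[C@H](C)OC(=O)[C@H]1C2=COC(/C=C/C(=O)OCC=C)=CC2=CC(=O)[C@@]1(C)O
F3 | step 5 | allyl (E)-3-[5-(2-tert-butoxy-2-oxoethyl)-4-thioxo-4H-pyran-2-yl]prop-2-enoate | C=CCOC(=O)/C=C/C1=CC(=S)C(CC(=O)OC(C)(C)C)=CO1
F4 | step 5 | 1-bromo-3,3-dimethoxybutan-2-one | CC(OC)(OC)C(=O)CBr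
F5 | step 5 | 2-[(E)-3-(allyloxy)-3-oxoprop-1-enyl]-5-(2-tert-butoxy-2-oxoethyl)-4-[(3,3-dimethoxy-2-oxobutyl)sulfanyl]pyrylium bromide | CC(OC)(OC)C(=O)CSc1cc(/C=C/C(=O)OCC=C)[o+]cc1CC(=O)OC(C)(C)C.[Br-]
F6 | step 5 | allyl (E)-3-[5-(2-tert-butoxy-2-oxoethyl)-4-(3,3-dimethoxy-2-oxobutylidene)-4H-pyran-2-yl]prop-2-enoate | C=CCOC(=O)/C=C/C1=CC(=CC(=O)C(C)(OC)OC)C(CC(=O)OC(C)(C)C)=CO1
F7 | step 10 | (7R,8R)-3-[(E)-3-(allyloxy)-3-oxoprop-1-enyl]-7-hydroxy-7-methyl-6-oxo-7,8-dihydro-6H-isochromene-8-carboxylic acid | O=C(O)[C@@H]1C2=COC(/C=C/C(=O)OCC=C)=CC2=CC(=O)[C@]1(C)O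
F8 | step 10 | (2R,4S)-4-methylhexan-2-ol | CC[C@H](C)C[C@@H](C)O
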